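The runs are simulated with made-up constants.

A racemate cannot show an excess of 90% of X over Q, taken as ([X] − [Q])/([X] + [Q]) (the enantiomeric excess), until [X]/[Q] has climbed from unity to 19.0. That climb is 4.25 doublings of [X]/[Q]; this count, the base-two logarithm of the ratio wanted, is the doublings needed. For the answer yes, the flask would have to double the ratio on average every 0.353 h within its 1.5 h.

in all of them: L 0.60 mM

| flask | Q | X | J | remark | time |
|---|---|---|---|---|---|
| north-west | 0.42 M | 0.42 M | 0.90 M | run made earlier |  |
| north | 0.66 M | 0.66 M | 0.90 M | run made earlier |  |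
| east | 0.30 M | 0.30 M | 1.4 M | run made earlier |  |
| flask | 0.30 M | 0.30 M | 0.900 M |  | 1.5 h |

| run | time / min | X / % | Q / % | D / % |
|---|---|---|---|---|
| north-west | 6.00 | 49.6 | 49.6 | 0.3 |
| north-west | 10.0 | 50.2 | 49.9 | 0.8 |
| north-west | 15.0 | 50.1 | 49.1 | 1.0 |
| north-west | 25.0 | 49.4 | 48.5 | 1.4 |
| north-west | 40.0 | 49.1 | 47.4 | 3.3 |
| north-west | 80.0 | 45.7 | 44.5 | 6.8 |
| north | 12.0 | 50.0 | 49.6 | 0 |
| north | 25.0 | 49.2 | 49.2 | 1.6 |
| north | 40.0 | 48.8 | 48.4 | 2.4 |
| north | 50.0 | 48.6 | 47.6 | 3.3 |
| north | 60.0 | 48.2 | 47.2 | 4.0 |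
| north | 80.0 | 47.4 | 46.5 | 6.0 |
| east | 6.00 | 49.4 | 49.8 | 0 |
| east | 10.0 | 49.6 | 49.7 | 0.7 |
| east | 20.0 | 49.5 | 48.4 | 1.4 |
| east | 40.0 | 48.3 | 47.8 | 4.2 |
| east | 80.0 | 45.6 | 44.1 | 9.1 |

(standard deviation of a reading: 0.3 percentage points)

- L is single-handed; Q and X are mirror images of each other, charged as a racemate, each of them at the stated concentration
- solid, in amounts per volume of the solution: J
- the earlier runs were read with a standard deviation of 0.3 percentage points
- at the start none of J is in solution

- whether the excess of X over Q among what is left of the two reaches 90% by 1.5 h (no / yes)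
- the highest excess of X over Q among what is left of the two up to 1.5 h

The east run has the same [Q], [X] and [L] as the flask, and more J. Its last reading, at 80.0 min, shows X 45.6% against Q 44.1%, each with a scatter of 0.3 percentage points. So one doubling takes about 27.6 h as read. That is slower than the pace wanted, by a factor of 78.2. Carried straight on and taken over from the east run, this estimate gives the flask 0.0543 doublings by 1.5 h, an excess of 1.88%, and so the answer no.

The forecast says no, with a top of 2%, on the ground that “selectivity is poor”.

The flask gives no and a top of 1.29%, under the reckoned 1.88%.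

    G + L + Q → L + D (k = 197 /M²/min)
    G + L + X → L + Z (k = 33.9 /M²/min)
    Q ⇌ X (k = 0.0435 /min)
    J ⇌ G, rate k4*(cs4 - [G]) while solid is left; crystals form when [G] > cs4 (solubility = 0.110 M, k = 0.0147 /min)
    L → E (k = 0.00646 /min)

In this scheme Q ⇌ X has a relaxation half-life of 0.133 h, short against 1.5 h. The top of the flask is worth 0.0372 doublings of the 4.25 needed. The neighbour flask, charged with 0.0010 M of L and otherwise the same, tops at 1.61%, which is 0.0465 doublings of the same 4.25, and it holds 12.3% of D at 1.50 h.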